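Kuwanon I is disconnected at the two bonds that join ring carbons C1 and C2 of its cyclohexene to the aroyl carbonyl and to the chalcone aryl ring. These substituents sit trans on adjacent carbons beside the C3=C4(CH3) alkene, the imprint of a 1,2-addition across one end of a 1,3-diene. One three-component step adds an aroyl radical (from an α-keto acid) and a nickel-bound aryl group to an enantiopure 5-aryl-1-methylcyclohexa-1,3-diene, whose single stereocentre (C6 of the product) steers both new centres trans. The precursor is this (R)-diene bearing the protected resorcinyl ring; a prenylated aryl keto acid and an acetyl-substituted 2,6-dialkoxyaryl bromide are its partners. Chalcone formation and deprotection follow.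

Key step: step 12

Remark on a structure: the diene that maps onto the target has its methyl group on the diene terminus remote from the aryl-bearing carbon, so it is 5-aryl-1-methylcyclohexa-1,3-diene (CC1=CC=C[C@H](Ar)C1). A 2-methyl isomer would put the methyl group on C3 of the product and is not used.

Remark on the chemistry (assumption): n-BuLi, MeLi, LiN(iPr)2 and lithium 2,2,6,6-tetramethylpiperidide are used as commercial solutions; methoxymethyl (MOM) ethers protect all phenols throughout.

Step 1
Reactants: 1 4-bromobenzene-1,3-diol (4-bromoresorcinol)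
Product: 2 1-bromo-2,4-bis(methoxymethoxy)benzene
Conditions: MOMCl, iPr2NEt, CH2Cl2, 0 °C → rt
Reagents that add atoms: chloromethyl methyl ether COCCl
Why: Twofold O-alkylation of the phenols by the reactive α-chloro ether under amine base (Williamson-type etherification); no stereocentre is involved.

Step 2
Reactants: 2 1-bromo-2,4-bis(methoxymethoxy)benzene
Product: 5 [2,4-bis(methoxymethoxy)phenyl]boronic acid, via aryllithium 3 (not isolated), via lithium arylborate 4 (not isolated)
Conditions: n-BuLi, THF, −78 °C; B(OiPr)3, −78 °C → rt; sat. aq NH4Cl, 0 °C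
Reagents that add atoms: triisopropyl borate CC(C)OB(OC(C)C)OC(C)C; water O; n-butyllithium [Li]CCCC (lithium of 3 and 4 only)
Why: Bromine–lithium exchange at −78 °C outpaces ortho-deprotonation, the aryllithium is borylated by the trialkyl borate, and near-neutral hydrolysis gives the boronic acid without touching the acetal protecting groups.

Step 3
Reactants: 5 [2,4-bis(methoxymethoxy)phenyl]boronic acid; 6 cyclohex-2-en-1-one
Product: 7 (3S)-3-[2,4-bis(methoxymethoxy)phenyl]cyclohexan-1-one
Conditions: [RhCl(C2H4)2]2 (1.5 mol %), (S)-BINAP (3.3 mol %), aq KOH (20 mol %), dioxane/H2O 10:1, 35 °C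
Reagents that add atoms: none
Why: Hayashi–Miyaura conjugate addition, in which the (S)-BINAP-bound arylrhodium species (monovalent rhodium) inserts the enone on one enantioface and water protonates the rhodium enolate; the established sense for arylboronic acids and cyclohexenone ((S)-ligand gives (S)-ketone) sets C3 as S, and a cyclooctadiene-free rhodium source avoids a racemic background pathway.

Step 4
Reactants: 7 (3S)-3-[2,4-bis(methoxymethoxy)phenyl]cyclohexan-1-one
Product: 9 (5S)-5-[2,4-bis(methoxymethoxy)phenyl]cyclohex-2-en-1-one, via silyl enol ether 8 (not isolated)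
Conditions: LiN(iPr)2, Me3SiCl (in situ quench), THF, −78 °C; then Pd(OAc)2 (1.05 equiv), MeCN, rt
Reagents that add atoms: chlorotrimethylsilane C[Si](C)(C)Cl (silicon of 8 only)
Why: Ito–Saegusa oxidation, in which kinetic deprotonation by the bulky amide should favour C6, remote from the aryl-bearing carbon, and palladation of the silyl enol ether followed by β-hydride elimination gives the enone; the regioisomeric 3-arylcyclohex-2-enone is achiral and separable, and the aryl-bearing stereocentre is not touched.

Step 5
Reactants: 9 (5S)-5-[2,4-bis(methoxymethoxy)phenyl]cyclohex-2-en-1-one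
Product: 10 (5S)-5-[2,4-bis(methoxymethoxy)phenyl]-1-methylcyclohex-2-en-1-ol
Conditions: MeLi, THF, −78 °C; H2O
Reagents that add atoms: methyllithium [Li]C
Why: 1,2-Addition of a hard organolithium to the enone carbonyl at low temperature; the new carbinol centre forms as an epimer mixture that is erased in step 6.

Step 6
Reactants: 10 (5S)-5-[2,4-bis(methoxymethoxy)phenyl]-1-methylcyclohex-2-en-1-ol
Product: 13 (5R)-5-[2,4-bis(methoxymethoxy)phenyl]-1-methylcyclohexa-1,3-diene, via allyl sulfenate 11 (not isolated), via allyl sulfoxide 12 (not isolated)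
Conditions: 2,4-(O2N)2C6H3SCl, Et3N, ClCH2CH2Cl, 0 → 50 °C
Reagents that add atoms: 2,4-dinitrobenzenesulfenyl chloride ClSc1ccc(cc1[N+](=O)[O-])[N+](=O)[O-] (sulfur and aryl group of 11 and 12 only)
Why: 1,4-Dehydration of an allylic alcohol by O-sulfenylation, [2,3]-sigmatropic sulfenate-to-sulfoxide rearrangement (Mislow–Evans type) and syn-elimination of the aryl sulfoxide: the only sp3 β-hydrogens of 12 are on the CH2 next to the aryl-bearing carbon, so the 1-methyl-1,3-diene forms regiospecifically, and the amine-buffered, acid-free medium leaves the stereocentre intact (its descriptor changes from S to R by priority only).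

Step 7
Reactants: 2 1-bromo-2,4-bis(methoxymethoxy)benzene; 14 1-bromo-3-methylbut-2-ene (prenyl bromide)
Product: 16 1-bromo-2,4-bis(methoxymethoxy)-3-(3-methylbut-2-en-1-yl)benzene, via aryllithium 15 (not isolated)
Conditions: lithium 2,2,6,6-tetramethylpiperidide, THF, −78 → −40 °C; 14, −78 °C → rt
Reagents that add atoms: lithium 2,2,6,6-tetramethylpiperidide [Li]N1C(C)(C)CCCC1(C)C (lithium of 15 only)
Why: Directed ortho-metalation, in which the non-nucleophilic lithium amide removes the proton flanked by the two methoxymethoxy groups without bromine–lithium exchange, followed by SN2 alkylation of the aryllithium at the primary allylic bromide.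

Step 8
Reactants: 16 1-bromo-2,4-bis(methoxymethoxy)-3-(3-methylbut-2-en-1-yl)benzene
Product: 19 2-[2,4-bis(methoxymethoxy)-3-(3-methylbut-2-en-1-yl)phenyl]-2-oxoacetic acid, via aryllithium 17 (not isolated), via keto ester 18 (not isolated)
Conditions: n-BuLi, THF, −78 °C; added to (CO2Et)2 (3 equiv), THF, −78 °C; then LiOH, H2O, 0 °C → rt; 1 M HCl to pH 3, 0 °C
Reagents that add atoms: diethyl oxalate CCOC(=O)C(=O)OCC; lithium hydroxide [Li+].[OH-]; n-butyllithium [Li]CCCC (lithium of 17 only)
Why: Bromine–lithium exchange, acylation of the aryllithium by excess diethyl oxalate (inverse addition at −78 °C stops at the keto ester) and mild saponification of the activated ester give the α-keto acid, which is purified by acid–base extraction.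

Step 9
Reactants: 20 2-bromobenzene-1,3-diol (2-bromoresorcinol)
Product: 21 1-(3-bromo-2,4-dihydroxyphenyl)ethan-1-one
Conditions: AcOH, ZnCl2, 130 °C
Reagents that add atoms: acetic acid CC(=O)O
Why: Nencki reaction (Friedel–Crafts acylation of a resorcinol by a carboxylic acid); the two activated ring positions are equivalent by symmetry, so only one regioisomer can form.

Step 10
Reactants: 21 1-(3-bromo-2,4-dihydroxyphenyl)ethan-1-one
Product: 22 1-[3-bromo-2,4-bis(methoxymethoxy)phenyl]ethan-1-one
Conditions: NaH (2.2 equiv), MOMCl, DMF, 0 °C → rt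
Reagents that add atoms: chloromethyl methyl ether COCCl
Why: Williamson-type O-alkylation of both sodium phenoxides, the strong base being needed for the hydrogen-bonded ortho-hydroxy group.

Step 11
Reactants: 23 2,4-dihydroxybenzaldehyde
Product: 24 2,4-bis(methoxymethoxy)benzaldehyde
Conditions: MOMCl, iPr2NEt, CH2Cl2, 0 → 40 °C
Reagents that add atoms: chloromethyl methyl ether COCCl
Why: Twofold O-alkylation of the phenols by the α-chloro ether under amine base (Williamson-type etherification).

Step 12
Reactants: 13 (5R)-5-[2,4-bis(methoxymethoxy)phenyl]-1-methylcyclohexa-1,3-diene; 19 2-[2,4-bis(methoxymethoxy)-3-(3-methylbut-2-en-1-yl)phenyl]-2-oxoacetic acid; 22 1-[3-bromo-2,4-bis(methoxymethoxy)phenyl]ethan-1-one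
Product: 25 {(1S,2S,6R)-2-[3-acetyl-2,6-bis(methoxymethoxy)phenyl]-6-[2,4-bis(methoxymethoxy)phenyl]-4-methylcyclohex-3-en-1-yl}[2,4-bis(methoxymethoxy)-3-(3-methylbut-2-en-1-yl)phenyl]methanone
Conditions: Ir[dF(CF3)ppy]2(dtbbpy)PF6 (2 mol %), NiBr2·glyme (10 mol %), 4,4'-di-tert-butyl-2,2'-bipyridine (12 mol %), Li2CO3, degassed DMA, 450 nm LEDs, 25 °C; 13 and 19 1.5 equiv each, 22 1.0 equiv
Reagents that add atoms: none
Why: Proposed new method: blue-light excitation of the iridium photocatalyst oxidises the lithium carboxylate of 19, loss of CO2 gives a nucleophilic aroyl radical that adds to the unsubstituted diene terminus of 13 (C1 of the product), and the resulting C2–C3–C4 allyl radical is captured by the arylnickel bromide formed from 22 and zerovalent nickel, reductive elimination from trivalent nickel forming the C2–aryl bond before the reduced photocatalyst returns monovalent nickel to the zerovalent state. The closest known reaction type is the nickel/photoredox three-component 1,2-dicarbofunctionalisation of acyclic 1,3-dienes (carbon radical plus aryl bromide), with the decarboxylative aroylation of aryl halides by α-keto acids as precedent for the radical source; a cyclic chiral diene, an aroyl radical and a di-ortho-alkoxy aryl bromide have not been combined. No ring is closed. C1 is controlled by the existing stereocentre (C6 of the product), the radical entering anti to its aryl group, and C2 is controlled by C1, nickel delivering the aryl group to the allyl face anti to the new aroyl group, which gives the all-trans array. The step needs 1,2- rather than 1,4-arylation and three-component coupling rather than direct aroyl–aryl coupling: the methyl group makes the distal allyl terminus C4 tertiary and so disfavours bond formation there, and the hindered arylnickel species should couple only slowly with the aroyl radical, which is instead intercepted by the excess diene.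

Step 13
Reactants: 25 the all-trans acetyl compound named in step 12; 24 2,4-bis(methoxymethoxy)benzaldehyde
Product: 26 kuwanon I octakis(methoxymethyl) ether (25 with the acetyl group converted into an (E)-3-[2,4-bis(methoxymethoxy)phenyl]prop-2-enoyl group; (1S,2S,6R) ring configuration unchanged)
Conditions: KOH (50 % aq), EtOH/THF, rt
Reagents that add atoms: none
Why: Claisen–Schmidt condensation, in which the methyl ketone enolate adds to the non-enolisable aldehyde and E1cB dehydration gives the E-enone; the ring C1–H is also α to a ketone, but the all-trans arrangement is the thermodynamic one, so reversible enolisation there cannot erode the configuration.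

Step 14
Reactants: 26 kuwanon I octakis(methoxymethyl) ether
Product: 27 kuwanon I
Conditions: HCl (3 M aq), MeOH/THF, 35 °C, argon
Reagents that add atoms: none
Why: Acid-catalysed acetal exchange with methanol (methoxymethyl ether cleavage) frees all eight phenols under conditions chosen to be mild for the prenyl group, the enone and the three stereocentres.

Compound list
1 | 4-bromobenzene-1,3-diol (4-bromoresorcinol) | Oc1ccc(Br)c(O)c1 | starting material
2 | 1-bromo-2,4-bis(methoxymethoxy)benzene | COCOc1ccc(Br)c(OCOC)c1 | intermediate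
3 | [2,4-bis(methoxymethoxy)phenyl]lithium | [Li]c1ccc(OCOC)cc1OCOC | intermediate
4 | lithium [2,4-bis(methoxymethoxy)phenyl]tri(propan-2-yloxy)borate | [Li+].CC(C)O[B-](OC(C)C)(OC(C)C)c1ccc(OCOC)cc1OCOC | intermediate
5 | [2,4-bis(methoxymethoxy)phenyl]boronic acid | OB(O)c1ccc(OCOC)cc1OCOC | intermediate
6 | cyclohex-2-en-1-one | O=C1C=CCCC1 | starting material
7 | (3S)-3-[2,4-bis(methoxymethoxy)phenyl]cyclohexan-1-one | O=C1C[C@@H](c2ccc(OCOC)cc2OCOC)CCC1 | intermediate
8 | {[(5S)-5-[2,4-bis(methoxymethoxy)phenyl]cyclohex-1-en-1-yl]oxy}trimethylsilane | C[Si](C)(C)OC1=CCC[C@H](c2ccc(OCOC)cc2OCOC)C1 | intermediate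
9 | (5S)-5-[2,4-bis(methoxymethoxy)phenyl]cyclohex-2-en-1-one | O=C1C[C@@H](c2ccc(OCOC)cc2OCOC)CC=C1 | intermediate
10 | (5S)-5-[2,4-bis(methoxymethoxy)phenyl]-1-methylcyclohex-2-en-1-ol (both C1 epimers) | CC1(O)C[C@@H](c2ccc(OCOC)cc2OCOC)CC=C1 | intermediate
11 | 1-({[(5S)-5-[2,4-bis(methoxymethoxy)phenyl]-1-methylcyclohex-2-en-1-yl]oxy}sulfanyl)-2,4-dinitrobenzene | CC1(OSc3ccc(cc3[N+](=O)[O-])[N+](=O)[O-])C[C@@H](c2ccc(OCOC)cc2OCOC)CC=C1 | intermediate
12 | 1-{[(5R)-5-[2,4-bis(methoxymethoxy)phenyl]-3-methylcyclohex-2-en-1-yl]sulfinyl}-2,4-dinitrobenzene (C1 and sulfur unspecified) | CC1=CC(S(=O)c3ccc(cc3[N+](=O)[O-])[N+](=O)[O-])C[C@H](c2ccc(OCOC)cc2OCOC)C1 | intermediate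
13 | (5R)-5-[2,4-bis(methoxymethoxy)phenyl]-1-methylcyclohexa-1,3-diene | CC1=CC=C[C@H](c2ccc(OCOC)cc2OCOC)C1 | intermediate
14 | 1-bromo-3-methylbut-2-ene (prenyl bromide) | CC(C)=CCBr | starting material
15 | [3-bromo-2,6-bis(methoxymethoxy)phenyl]lithium | [Li]c1c(OCOC)ccc(Br)c1OCOC | intermediate
16 | 1-bromo-2,4-bis(methoxymethoxy)-3-(3-methylbut-2-en-1-yl)benzene | CC(C)=CCc1c(OCOC)ccc(Br)c1OCOC | intermediate
17 | [2,4-bis(methoxymethoxy)-3-(3-methylbut-2-en-1-yl)phenyl]lithium | [Li]c1ccc(OCOC)c(CC=C(C)C)c1OCOC | intermediate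
18 | ethyl 2-[2,4-bis(methoxymethoxy)-3-(3-methylbut-2-en-1-yl)phenyl]-2-oxoacetate | CCOC(=O)C(=O)c1ccc(OCOC)c(CC=C(C)C)c1OCOC | intermediate
19 | 2-[2,4-bis(methoxymethoxy)-3-(3-methylbut-2-en-1-yl)phenyl]-2-oxoacetic acid | O=C(O)C(=O)c1ccc(OCOC)c(CC=C(C)C)c1OCOC | intermediate
20 | 2-bromobenzene-1,3-diol (2-bromoresorcinol) | Oc1cccc(O)c1Br | starting material
21 | 1-(3-bromo-2,4-dihydroxyphenyl)ethan-1-one | CC(=O)c1ccc(O)c(Br)c1O | intermediate
22 | 1-[3-bromo-2,4-bis(methoxymethoxy)phenyl]ethan-1-one | CC(=O)c1ccc(OCOC)c(Br)c1OCOC | intermediate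
23 | 2,4-dihydroxybenzaldehyde | O=Cc1ccc(O)cc1O | starting material
24 | 2,4-bis(methoxymethoxy)benzaldehyde | O=Cc1ccc(OCOC)cc1OCOC | intermediate
25 | {(1S,2S,6R)-2-[3-acetyl-2,6-bis(methoxymethoxy)phenyl]-6-[2,4-bis(methoxymethoxy)phenyl]-4-methylcyclohex-3-en-1-yl}[2,4-bis(methoxymethoxy)-3-(3-methylbut-2-en-1-yl)phenyl]methanone | O=C(c1ccc(OCOC)c(CC=C(C)C)c1OCOC)[C@@H]2[C@@H](c3c(OCOC)ccc(C(C)=O)c3OCOC)C=C(C)C[C@H]2c2ccc(OCOC)cc2OCOC | intermediate
26 | kuwanon I octakis(methoxymethyl) ether, (1S,2S,6R) ring configuration and E enone | O=C(c1ccc(OCOC)c(CC=C(C)C)c1OCOC)[C@@H]2[C@@H](c3c(OCOC)ccc(C(=O)/C=C/c4ccc(OCOC)cc4OCOC)c3OCOC)C=C(C)C[C@H]2c2ccc(OCOC)cc2OCOC | intermediate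
27 | kuwanon I | CC(C)=CCc1c(O)ccc(C(=O)[C@@H]2[C@@H](c3c(O)ccc(C(=O)/C=C/c4ccc(O)cc4O)c3O)C=C(C)C[C@H]2c2ccc(O)cc2O)c1O | target

Total step count: 14.
Longest linear sequence: 9 steps (steps 1, 2, 3, 4, 5, 6, 12, 13, 14, from 4-bromoresorcinol).

Steps most likely to fail

1. Step 12 (proposed new method). Several processes could divert it:
- the aroyl radical may be captured by the arylnickel species before it meets the diene, giving two-component ketone formation;
- the photocatalyst may sensitise the cyclic diene, which could then dimerise or lose hydrogen to an arene;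
- the hindered arylnickel species may capture the secondary allyl radical too slowly;
- arylation may occur with poor facial or 1,2/1,4 control.

The fallback uses known chemistry, sets out from 16, 22 and 24 and comes back to the route at 25. Bromine–lithium exchange of 16 (n-BuLi, THF, −78 °C) and acylation with N-methoxy-N-methylacetamide would give the methyl ketone 1-[2,4-bis(methoxymethoxy)-3-(3-methylbut-2-en-1-yl)phenyl]ethan-1-one F1. Claisen–Schmidt condensation of F1 with 24 (KOH, EtOH) would give the chalcone (2E)-1-[2,4-bis(methoxymethoxy)-3-(3-methylbut-2-en-1-yl)phenyl]-3-[2,4-bis(methoxymethoxy)phenyl]prop-2-en-1-one F2. Hydroboration of commercial 2-methylbut-1-en-3-yne with pinacolborane (Cp2ZrHCl cat.) would give the dienylboronate 4,4,5,5-tetramethyl-2-[(1E)-3-methylbuta-1,3-dien-1-yl]-1,3,2-dioxaborolane F3. Suzuki–Miyaura coupling of F3 with 22 (PdCl2(dppf), K3PO4, dioxane/H2O, 80 °C) would give the aryl diene 1-{2,4-bis(methoxymethoxy)-3-[(1E)-3-methylbuta-1,3-dien-1-yl]phenyl}ethan-1-one F4. A thermal Diels–Alder reaction of F2 with F4 (toluene, sealed tube, 160 °C) should give the ortho/para-oriented adduct as two racemic diastereomers: the all-trans (exo) racemate, that is 25 together with its (1R,2R,6S) enantiomer F5, and the cis,trans (endo) diastereomer F6. Chromatography would remove F6 and HPLC on a chiral stationary phase would remove F5, leaving 25. This fallback gives up absolute stereocontrol and pays for it with a resolution.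

2. Step 6. The sulfenyl chloride may attack the electron-rich resorcinyl ring in competition with O-sulfenylation. The liberated sulfenic acid may add back to the diene. The diene may drift into conjugation with the arene, which would destroy the stereocentre.

The fallback sets out from 10 and comes back at 13. Oxidative 1,3-transposition of 10 with pyridinium chlorochromate (C5H5NH)[CrO3Cl] (CH2Cl2, rt) would give the β-methyl enone (5R)-5-[2,4-bis(methoxymethoxy)phenyl]-3-methylcyclohex-2-en-1-one F7. Kinetic deprotonation of F7 at C6 (LiN(iPr)2, THF, −78 °C) and O-triflation with PhNTf2 would give the cross-conjugated dienyl triflate (3R)-3-[2,4-bis(methoxymethoxy)phenyl]-5-methylcyclohexa-1,5-dien-1-yl trifluoromethanesulfonate F8. Palladium-catalysed formate reduction of F8 (Pd(OAc)2, PPh3, HCO2H, Bu3N, DMF, 60 °C) would replace the triflate by hydrogen and give 13. The regiochemistry then rests on kinetic α'-deprotonation of an enone.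

3. Step 14. Under protic acid the prenyl group may cyclise onto the neighbouring phenol (chroman formation), the 2'-hydroxychalcone may close to a flavanone, or the eight acetals may be cleaved incompletely.

The fallback sets out from 26 and comes back at 27. Treatment of 26 with TMSOTf and 2,2'-bipyridyl (CH2Cl2, 0 °C → rt) exchanges each aryl methoxymethyl ether for a silyl ether under aprotic, buffered conditions and would give kuwanon I octakis(trimethylsilyl) ether F9. Neutral hydrolysis of F9 (H2O/THF, rt) would cleave the aryl silyl ethers and give 27.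

Further compounds
F1 | step 12 | 1-[2,4-bis(methoxymethoxy)-3-(3-methylbut-2-en-1-yl)phenyl]ethan-1-one | CC(=O)c1ccc(OCOC)c(CC=C(C)C)c1OCOC
F2 | step 12 | (2E)-1-[2,4-bis(methoxymethoxy)-3-(3-methylbut-2-en-1-yl)phenyl]-3-[2,4-bis(methoxymethoxy)phenyl]prop-2-en-1-one | O=C(/C=C/c1ccc(OCOC)cc1OCOC)c1ccc(OCOC)c(CC=C(C)C)c1OCOC
F3 | step 12 | 4,4,5,5-tetramethyl-2-[(1E)-3-methylbuta-1,3-dien-1-yl]-1,3,2-dioxaborolane | CC(=C)/C=C/B1OC(C)(C)C(C)(C)O1
F4 | step 12 | 1-{2,4-bis(methoxymethoxy)-3-[(1E)-3-methylbuta-1,3-dien-1-yl]phenyl}ethan-1-one | CC(=O)c1ccc(OCOC)c(/C=C/C(C)=C)c1OCOC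
F5 | step 12 | (1R,2R,6S) enantiomer of 25 | O=C(c1ccc(OCOC)c(CC=C(C)C)c1OCOC)[C@H]2[C@H](c3c(OCOC)ccc(C(C)=O)c3OCOC)C=C(C)C[C@@H]2c2ccc(OCOC)cc2OCOC
F6 | step 12 | cis,trans (endo) diastereomer of 25, racemic, (1S,2R,6R) enantiomer drawn | O=C(c1ccc(OCOC)c(CC=C(C)C)c1OCOC)[C@@H]2[C@H](c3c(OCOC)ccc(C(C)=O)c3OCOC)C=C(C)C[C@H]2c2ccc(OCOC)cc2OCOC
F7 | step 6 | (5R)-5-[2,4-bis(methoxymethoxy)phenyl]-3-methylcyclohex-2-en-1-one | CC1=CC(=O)C[C@H](c2ccc(OCOC)cc2OCOC)C1
F8 | step 6 | (3R)-3-[2,4-bis(methoxymethoxy)phenyl]-5-methylcyclohexa-1,5-dien-1-yl trifluoromethanesulfonate | CC1=CC(OS(=O)(=O)C(F)(F)F)=C[C@H](c2ccc(OCOC)cc2OCOC)C1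
F9 | step 14 | kuwanon I octakis(trimethylsilyl) ether | CC(C)=CCc1c(O[Si](C)(C)C)ccc(C(=O)[C@@H]2[C@@H](c3c(O[Si](C)(C)C)ccc(C(=O)/C=C/c4ccc(O[Si](C)(C)C)cc4O[Si](C)(C)C)c3O[Si](C)(C)C)C=C(C)C[C@H]2c2ccc(O[Si](C)(C)C)cc2O[Si](C)(C)C)c1O[Si](C)(C)C
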